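**Retrosynthetic overview**
1. Target 27 ⇐ reagent-controlled Shi epoxidation of the C3=C4 alkene of macrocyclic trienolide 26 (oxirane formed last).
2. 26 ⇐ ring contraction of a 15-membered cyclic boronate (boron bridging C7 and C8): 1,2-shift of the C8 alkenyl group from B to C7, then C–B oxidation. This closes the 14-membered carbocycle and sets C7–OH from open-chain 22.
3. 22 ⇐ indium Barbier allylation/lactonisation joining C14 (α-hydroxy aldehyde from 8) to C1 (2-(bromomethyl)enoate 17); the γ-lactone is the first ring formed.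
4. 8 ⇐ crotonaldehyde acetal (Shi epoxidation, Cu-catalysed Grignard opening, α-hydroalumination/borylation); 17 ⇐ pent-4-yn-1-ol (carboalumination/allylation, sparteine-mediated sulfinylation, cross-metathesis).
5. Ring order: lactone (step 8) → 14-membered carbocycle (step 10) → oxirane (step 11).

Assumption: atoms are numbered as in cembranes (ring C1–C14; C1 carries C15(=C17H2)–C16(=O)O– closing to O–C14; C18 methyl on C4, C19 on C8, C20 methyl on C12), and open-chain precursors keep these numbers.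

**Step 1**
Reactants: 1 (2E)-1,1-dimethoxybut-2-ene
Product: 2 (2R,3S)-2-(dimethoxymethyl)-3-methyloxirane
Conditions: L-fructose-derived Shi ketone (ent-Shi ketone, 30 mol %), Oxone (2KHSO5·KHSO4·K2SO4), K2CO3, n-Bu4NHSO4, MeCN/CH2(OMe)2/aq. Na2B4O7 buffer, 0 °C
Reagents that add atoms: potassium peroxymonosulfate (Oxone), [K+].[O-]S(=O)(=O)OO
Why: Shi asymmetric epoxidation: the chiral dioxirane transfers oxygen to the E-alkene through a spiro transition state on the face that gives the (2R,3S)-trans-epoxide, fixing C13 and (after inversion in step 2) C12.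

**Step 2**
Reactants: 2 (2R,3S)-2-(dimethoxymethyl)-3-methyloxirane; 3 (5-chloropent-1-yn-1-yl)trimethylsilane
Product: 6 (2R,3S)-1,1-dimethoxy-3-methyloct-7-yn-2-ol, via Grignard reagent 4 (not isolated), via silylated alkynol 5 (not isolated)
Conditions: 3, Mg, THF, 60 °C; then CuI (10 mol %), 2, THF, −40 → 0 °C; then MeOH, K2CO3, 23 °C
Reagents that add atoms: none
Why: Copper-catalysed SN2 epoxide opening by the Grignard reagent occurs with inversion at the methyl-bearing carbon (the acetal-bearing carbon is sterically and inductively deactivated), so the trans-epoxide gives the 12,13-syn methyl/hydroxyl pair (12S,13R); methanolysis then cleaves the alkynyl C–Si bond.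

**Step 3**
Reactants: 6 (2R,3S)-1,1-dimethoxy-3-methyloct-7-yn-2-ol
Product: 8 (2R,3S)-1,1-dimethoxy-3-methyl-7-(4,4,5,5-tetramethyl-1,3,2-dioxaborolan-2-yl)oct-7-en-2-ol, via alkenylalane 7 (not isolated)
Conditions: i-Bu2AlH (2.5 equiv), NiCl2(dppp) (3 mol %), THF, 0 → 23 °C; then MeOBpin, 0 → 23 °C; aq. KNaC4H4O6 work-up
Reagents that add atoms: 2-methoxy-4,4,5,5-tetramethyl-1,3,2-dioxaborolane (MeOBpin), COB1OC(C)(C)C(C)(C)O1
Why: Nickel-catalysed α-selective hydroalumination of the terminal alkyne places aluminium on the internal carbon, and aluminium-to-boron exchange with MeOBpin gives the 1,1-disubstituted alkenyl boronate without touching a stereocentre.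

**Step 4**
Reactants: 9 pent-4-yn-1-ol; 10 3-bromoprop-1-ene (allyl bromide)
Product: 12 (4E)-4-methylocta-4,7-dien-1-ol, via alkenylalane 11 (not isolated)
Conditions: Me3Al (3 equiv), Cp2ZrCl2 (25 mol %), CH2Cl2, 0 → 23 °C; then 10, Pd(PPh3)4 (5 mol %), THF, 23 °C
Reagents that add atoms: trimethylaluminium, C[Al](C)C
Why: Negishi zirconium-catalysed carboalumination adds methyl and aluminium syn across the alkyne (E-trisubstituted C3=C4), and palladium-catalysed alkenyl–allyl cross-coupling with retention gives the skipped diene.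

**Step 5**
Reactants: 12 (4E)-4-methylocta-4,7-dien-1-ol
Product: 13 (4E)-4-methylocta-4,7-dien-1-yl 2,4,6-tri(propan-2-yl)benzoate
Conditions: 2,4,6-i-Pr3C6H2COCl, Et3N, DMAP (cat.), CH2Cl2, 40 °C
Reagents that add atoms: 2,4,6-tri(propan-2-yl)benzoyl chloride, CC(C)c1cc(C(C)C)c(C(=O)Cl)c(C(C)C)c1
Why: DMAP-catalysed acylation installs the hindered benzoate that directs α-lithiation and later acts as the leaving group of the 1,2-shift.

**Step 6**
Reactants: 13 (4E)-4-methylocta-4,7-dien-1-yl 2,4,6-tri(propan-2-yl)benzoate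
Product: 15 (1S,4E)-4-methyl-1-[(S)-4-methylbenzenesulfinyl]octa-4,7-dien-1-yl 2,4,6-tri(propan-2-yl)benzoate, via lithiated benzoate 14 (not isolated)
Conditions: s-BuLi, (−)-sparteine, Et2O, −78 °C, 5 h; then (1R,2S,5R)-menthyl (S)-4-methylbenzenesulfinate, −78 → 23 °C
Reagents that add atoms: (1R,2S,5R)-menthyl (S)-4-methylbenzenesulfinate, C[C@@H]1CC[C@H]([C@@H](C1)O[S@](=O)c1ccc(C)cc1)C(C)C
Why: Hoppe-type sparteine-mediated asymmetric deprotonation removes the pro-S α-hydrogen to give the configurationally stable (S)-lithiated benzoate, which is sulfinylated with retention at carbon and inversion at sulfur (Andersen substitution), storing the C7 carbenoid in bench-stable form.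

**Step 7**
Reactants: 15 (1S,4E)-4-methyl-1-[(S)-4-methylbenzenesulfinyl]octa-4,7-dien-1-yl 2,4,6-tri(propan-2-yl)benzoate; 16 methyl 2-(bromomethyl)prop-2-enoate
Product: 17 methyl (2Z,5E,9S)-2-(bromomethyl)-6-methyl-9-[(S)-4-methylbenzenesulfinyl]-9-{[2,4,6-tri(propan-2-yl)benzoyl]oxy}nona-2,5-dienoate
Conditions: 16 (4 equiv), second-generation Hoveyda–Grubbs catalyst (10 mol %), 1,4-benzoquinone (10 mol %), CH2Cl2, 40 °C
Reagents that add atoms: none
Why: Olefin cross-metathesis of the monosubstituted terminal alkene with the 1,1-disubstituted acrylate (the trisubstituted alkene is inert) gives the thermodynamically preferred (Z)-2-(bromomethyl)enoate with loss of ethene.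

**Step 8**
Reactants: 8 (2R,3S)-1,1-dimethoxy-3-methyl-7-(4,4,5,5-tetramethyl-1,3,2-dioxaborolan-2-yl)oct-7-en-2-ol; 17 methyl (2Z,5E,9S)-2-(bromomethyl)-6-methyl-9-[(S)-4-methylbenzenesulfinyl]-9-{[2,4,6-tri(propan-2-yl)benzoyl]oxy}nona-2,5-dienoate
Product: 21 (4S,5R)-5-[(1R,2S)-1-hydroxy-2-methyl-6-(4,4,5,5-tetramethyl-1,3,2-dioxaborolan-2-yl)hept-6-en-1-yl]-4-{(2E,6S)-3-methyl-6-[(S)-4-methylbenzenesulfinyl]-6-[2,4,6-tri(propan-2-yl)benzoyloxy]hex-2-en-1-yl}-3-methylideneoxolan-2-one, via hydroxy aldehyde 18 (not isolated), via allylindium species 19 (not isolated), via hydroxy ester 20 (not isolated)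
Conditions: 8, Amberlyst 15, THF/H2O, 40 °C, filter; then 17, In powder, THF/H2O (1:1), 23 °C; then p-TsOH (cat.), CH2Cl2, 23 °C
Reagents that add atoms: water, O
Why: Acetal hydrolysis is followed by an indium-mediated Barbier allylation in water, in which the γ-carbon of the (Z)-allylindium adds through a chair transition state chelated by the free α-hydroxyl to give the 13,14-syn (Cram-chelate) and 14,1-syn relationships; the γ-hydroxy ester then lactonises to the cis-fused α-methylene-γ-butyrolactone (14R,1S).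

**Step 9**
Reactants: 21 (the lactone alcohol of step 8)
Product: 22 (1R,2S)-2-methyl-1-[(2R,3S)-3-{(2E,6S)-3-methyl-6-[(S)-4-methylbenzenesulfinyl]-6-[2,4,6-tri(propan-2-yl)benzoyloxy]hex-2-en-1-yl}-4-methylidene-5-oxooxolan-2-yl]-6-(4,4,5,5-tetramethyl-1,3,2-dioxaborolan-2-yl)hept-6-en-1-yl acetate
Conditions: Ac2O, pyridine, DMAP (cat.), CH2Cl2, 0 °C
Reagents that add atoms: acetic anhydride, CC(=O)OC(C)=O
Why: DMAP-catalysed acetylation of the only free hydroxyl (C13) proceeds with retention and removes the last acidic proton before the organomagnesium step.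

**Step 10**
Reactants: 22 (the open-chain acetate of step 9)
Product: 26 (1S,3E,7R,12S,13R,14R)-13-acetoxy-7-hydroxycembra-3,8(19),15(17)-trien-16,14-olide, via magnesium carbenoid 23 (not isolated), via cyclic boronate complex 24 (not isolated), via allylboronate 25 (not isolated)
Conditions: i-PrMgCl·LiCl (1.3 equiv), THF, 1 mM, −78 °C, 1 h; → 23 °C, then 40 °C; then 30% H2O2, pH 7 phosphate buffer, 0 °C
Reagents that add atoms: hydrogen peroxide, OO
Why: Proposed new method: sulfoxide–magnesium exchange (faster at −78 °C than attack of i-PrMgCl on Bpin, lactone or acetate) unmasks a configurationally stable α-(acyloxy)alkylmagnesium carbenoid that is captured intramolecularly by the C8 alkenyl-Bpin to give a 15-membered cyclic boronate; on warming, the C8 alkenyl group migrates from boron to C7 antiperiplanar to the departing triisopropylbenzoate (invertive at C7, so the (S)-carbenoid gives the (7R)-allylboronate), contracting the boracycle to the 14-membered carbocycle, and stereoretentive C–B oxidation gives the (7R)-allylic alcohol; the closest known reactions are the intermolecular lithiation–borylation type 1,2-metallate rearrangement of sulfoxide-derived lithium and magnesium carbenoids with boronic esters and the ring contraction of small cyclic boronate complexes, neither of which has been used to close a macrocycle.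

**Step 11**
Reactants: 26 (1S,3E,7R,12S,13R,14R)-13-acetoxy-7-hydroxycembra-3,8(19),15(17)-trien-16,14-olide
Product: 27 (1S,3R,4R,7R,12S,13R,14R)-13-acetoxy-3,4-epoxy-7-hydroxycembra-8(19),15(17)-dien-16,14-olide (CNP0230083.2)
Conditions: D-fructose-derived Shi ketone (30 mol %), Oxone (2KHSO5·KHSO4·K2SO4), K2CO3, n-Bu4NHSO4, MeCN/CH2(OMe)2/aq. Na2B4O7 buffer, 0 °C
Reagents that add atoms: potassium peroxymonosulfate (Oxone), [K+].[O-]S(=O)(=O)OO
Why: Shi asymmetric epoxidation: the D-fructose-derived dioxirane epoxidises the electron-rich E-trisubstituted C3=C4 alkene on the face that gives the (3R,4R)-epoxide under reagent control, while the 1,1-disubstituted allylic alkene and the electron-poor α-methylene lactone react much more slowly.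

**Compound list**
1 | (2E)-1,1-dimethoxybut-2-ene (crotonaldehyde dimethyl acetal) | C/C=C/C(OC)OC | starting material
2 | (2R,3S)-2-(dimethoxymethyl)-3-methyloxirane | C[C@@H]1O[C@H]1C(OC)OC | intermediate
3 | (5-chloropent-1-yn-1-yl)trimethylsilane | C[Si](C)(C)C#CCCCCl | starting material
4 | [5-(trimethylsilyl)pent-4-yn-1-yl]magnesium chloride | C[Si](C)(C)C#CCCC[Mg]Cl | intermediate
5 | (2R,3S)-1,1-dimethoxy-3-methyl-8-(trimethylsilyl)oct-7-yn-2-ol | C[Si](C)(C)C#CCCC[C@H](C)[C@@H](O)C(OC)OC | intermediate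
6 | (2R,3S)-1,1-dimethoxy-3-methyloct-7-yn-2-ol | C#CCCC[C@H](C)[C@@H](O)C(OC)OC | intermediate
7 | alkenylalane from 6: Al(i-Bu)2 on the internal alkene carbon (C8), hydroxyl as O–Al(i-Bu)2 | C=C([Al](CC(C)C)CC(C)C)CCC[C@H](C)[C@@H](O[Al](CC(C)C)CC(C)C)C(OC)OC | intermediate
8 | (2R,3S)-1,1-dimethoxy-3-methyl-7-(4,4,5,5-tetramethyl-1,3,2-dioxaborolan-2-yl)oct-7-en-2-ol | C=C(B1OC(C)(C)C(C)(C)O1)CCC[C@H](C)[C@@H](O)C(OC)OC | intermediate
9 | pent-4-yn-1-ol | C#CCCCO | starting material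
10 | 3-bromoprop-1-ene (allyl bromide) | C=CCBr | starting material
11 | (E)-alkenylalane from 9: AlMe2 on C3 cis to the new methyl, hydroxyl as O–AlMe2 | C[Al](C)/C=C(\C)CCCO[Al](C)C | intermediate
12 | (4E)-4-methylocta-4,7-dien-1-ol | OCCC/C(C)=C/CC=C | intermediate
13 | (4E)-4-methylocta-4,7-dien-1-yl 2,4,6-tri(propan-2-yl)benzoate | C=CC/C=C(\C)CCCOC(=O)c1c(C(C)C)cc(C(C)C)cc1C(C)C | intermediate
14 | (1S,4E)-1-lithio-4-methylocta-4,7-dien-1-yl 2,4,6-tri(propan-2-yl)benzoate (sparteine complex) | C=CC/C=C(\C)CC[C@@H](OC(=O)c1c(C(C)C)cc(C(C)C)cc1C(C)C)[Li] | intermediate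
15 | (1S,4E)-4-methyl-1-[(S)-4-methylbenzenesulfinyl]octa-4,7-dien-1-yl 2,4,6-tri(propan-2-yl)benzoate | C=CC/C=C(\C)CC[C@@H](OC(=O)c1c(C(C)C)cc(C(C)C)cc1C(C)C)[S@@](=O)c1ccc(C)cc1 | intermediate
16 | methyl 2-(bromomethyl)prop-2-enoate | C=C(CBr)C(=O)OC | starting material
17 | methyl (2Z,5E,9S)-2-(bromomethyl)-6-methyl-9-[(S)-4-methylbenzenesulfinyl]-9-{[2,4,6-tri(propan-2-yl)benzoyl]oxy}nona-2,5-dienoate | COC(=O)/C(CBr)=C/C/C=C(\C)CC[C@@H](OC(=O)c1c(C(C)C)cc(C(C)C)cc1C(C)C)[S@@](=O)c1ccc(C)cc1 | intermediate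
18 | (2R,3S)-2-hydroxy-3-methyl-7-(4,4,5,5-tetramethyl-1,3,2-dioxaborolan-2-yl)oct-7-enal | C=C(B1OC(C)(C)C(C)(C)O1)CCC[C@H](C)[C@@H](O)C=O | intermediate
19 | allylindium species from 17 (drawn as the σ-allyl dibromoindium compound) | COC(=O)/C(C[In](Br)Br)=C/C/C=C(\C)CC[C@@H](OC(=O)c1c(C(C)C)cc(C(C)C)cc1C(C)C)[S@@](=O)c1ccc(C)cc1 | intermediate
20 | methyl (3S,4R,5R,6S)-4,5-dihydroxy-6-methyl-3-{(2E,6S)-3-methyl-6-[(S)-4-methylbenzenesulfinyl]-6-[2,4,6-tri(propan-2-yl)benzoyloxy]hex-2-en-1-yl}-2-methylidene-10-(4,4,5,5-tetramethyl-1,3,2-dioxaborolan-2-yl)undec-10-enoate | C=C(B1OC(C)(C)C(C)(C)O1)CCC[C@H](C)[C@@H](O)[C@H](O)[C@H](C(=C)C(=O)OC)C/C=C(\C)CC[C@@H](OC(=O)c1c(C(C)C)cc(C(C)C)cc1C(C)C)[S@@](=O)c1ccc(C)cc1 | intermediate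
21 | (4S,5R)-5-[(1R,2S)-1-hydroxy-2-methyl-6-(4,4,5,5-tetramethyl-1,3,2-dioxaborolan-2-yl)hept-6-en-1-yl]-4-{(2E,6S)-3-methyl-6-[(S)-4-methylbenzenesulfinyl]-6-[2,4,6-tri(propan-2-yl)benzoyloxy]hex-2-en-1-yl}-3-methylideneoxolan-2-one | C=C(B1OC(C)(C)C(C)(C)O1)CCC[C@H](C)[C@@H](O)[C@@H]2OC(=O)C(=C)[C@@H]2C/C=C(\C)CC[C@@H](OC(=O)c1c(C(C)C)cc(C(C)C)cc1C(C)C)[S@@](=O)c1ccc(C)cc1 | intermediate
22 | 13-O-acetate of 21 (name in step 9) | C=C(B1OC(C)(C)C(C)(C)O1)CCC[C@H](C)[C@@H](OC(C)=O)[C@@H]2OC(=O)C(=C)[C@@H]2C/C=C(\C)CC[C@@H](OC(=O)c1c(C(C)C)cc(C(C)C)cc1C(C)C)[S@@](=O)c1ccc(C)cc1 | intermediate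
23 | magnesium carbenoid: 22 with the sulfinyl group at C7 replaced by MgCl (7S) | C=C(B1OC(C)(C)C(C)(C)O1)CCC[C@H](C)[C@@H](OC(C)=O)[C@@H]2OC(=O)C(=C)[C@@H]2C/C=C(\C)CC[C@@H](OC(=O)c1c(C(C)C)cc(C(C)C)cc1C(C)C)[Mg]Cl | intermediate
24 | chloromagnesium salt of the 15-membered cyclic pinacolato borate: boron bonded to C7 (7S, still carrying the triisopropylbenzoate) and to C8 | C=C1CCC[C@H](C)[C@@H](OC(C)=O)[C@@H]2OC(=O)C(=C)[C@@H]2C/C=C(\C)CC[C@@H](OC(=O)c3c(C(C)C)cc(C(C)C)cc3C(C)C)[B-]14OC(C)(C)C(C)(C)O4.Cl[Mg+] | intermediate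
25 | (1S,3E,7R,12S,13R,14R)-13-acetoxy-7-(4,4,5,5-tetramethyl-1,3,2-dioxaborolan-2-yl)cembra-3,8(19),15(17)-trien-16,14-olide | C=C1CCC[C@H](C)[C@@H](OC(C)=O)[C@@H]2OC(=O)C(=C)[C@@H]2C/C=C(\C)CC[C@H]1B3OC(C)(C)C(C)(C)O3 | intermediate
26 | (1S,3E,7R,12S,13R,14R)-13-acetoxy-7-hydroxycembra-3,8(19),15(17)-trien-16,14-olide | C=C1CCC[C@H](C)[C@@H](OC(C)=O)[C@@H]2OC(=O)C(=C)[C@@H]2C/C=C(\C)CC[C@H]1O | intermediate
27 | (1S,3R,4R,7R,12S,13R,14R)-13-acetoxy-3,4-epoxy-7-hydroxycembra-8(19),15(17)-dien-16,14-olide | C=C1CCC[C@H](C)[C@@H](OC(C)=O)[C@@H]2OC(=O)C(=C)[C@@H]2C[C@H]2O[C@]2(C)CC[C@H]1O | target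

**Totals**
Total step count: 11. Longest linear sequence: 8 steps (steps 4–11).

**Three steps most likely to fail, with fallbacks**

Step 10 (the proposed macrocyclic boronate ring contraction). Risks are slow 15-membered boronate formation, attack of the carbenoid on the lactone or acetate, and incomplete migration. The fallback uses known chemistry only, sets out from alkyne 6 and dienol 12, and comes back at macrocycle 26. The alkenylalane 7 made from 6 as in step 3 is quenched with I2 instead of MeOBpin to give (2R,3S)-7-iodo-1,1-dimethoxy-3-methyloct-7-en-2-ol F1, which is hydrolysed as in step 8 to (2R,3S)-2-hydroxy-7-iodo-3-methyloct-7-enal F2. Dienol 12 undergoes cross-metathesis with 16 (same catalyst as step 7, no sulfoxide present) to methyl (2Z,5E)-2-(bromomethyl)-9-hydroxy-6-methylnona-2,5-dienoate F3. Indium-mediated coupling of F2 with F3 and acid lactonisation, as in step 8, give the lactone diol F4. TEMPO/PhI(OAc)2 oxidises only the primary alcohol to the aldehyde F5, and Ac2O/pyridine gives the acetate aldehyde F6. An intramolecular Nozaki–Hiyama–Kishi coupling (CrCl2, NiCl2 cat., DMSO/THF, high dilution) then closes the C7–C8 bond and gives 26. The 7R epimer is favoured with a chiral sulfonamide ligand on chromium, or corrected by Dess–Martin oxidation and CBS reduction.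

Step 7 (cross-metathesis in the presence of a sulfoxide that can bind ruthenium, and a skipped diene that can isomerise). The fallback avoids metathesis, sets out from pent-4-yn-1-ol 9, and comes back at bromide 17. Acylation of 9 as in step 5 gives pent-4-yn-1-yl 2,4,6-tri(propan-2-yl)benzoate F7. Carboalumination as in step 4, conversion to the alanate with n-BuLi and opening of oxirane (Negishi) give the homoallylic alcohol F8. Lithiation of its lithium alkoxide (2.4 equiv s-BuLi, (−)-sparteine) and sulfinylation as in step 6 give the sulfinyl alcohol F9. Dess–Martin oxidation gives the β,γ-unsaturated aldehyde F10, used at once. A Morita–Baylis–Hillman reaction with methyl acrylate (DABCO) gives the allylic alcohol F11 as a mixture of carbinol epimers, and SN2′ bromination (NBS, Me2S) returns 17.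

Step 8 (three-stereocentre Barbier union). The risk is incomplete chelation control at C14 or a sluggish hydroxy aldehyde. The fallback replaces the aqueous indium reaction with a Lewis-acid chelation-controlled allylstannane addition, sets out from 8 and 17, and comes back at lactone 21. Alcohol 8 is protected (NaH, 4-methoxybenzyl chloride) as the 4-methoxybenzyl ether F12 and hydrolysed (Amberlyst 15, THF/H2O) to the α-alkoxy aldehyde F13. Bromide 17 is converted with (Bu3Sn)2 and Pd(PPh3)4 (cat.) into the allylstannane F14. MgBr2·OEt2 in CH2Cl2 at −78 °C chelates the aldehyde and its α-ether, and anti-SE2′ addition of F14 (Keck-type, syn,syn) followed by acid lactonisation gives the protected lactone F15. DDQ removes the 4-methoxybenzyl group and returns 21.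

**Further compounds**
F1 | step 10 | (2R,3S)-7-iodo-1,1-dimethoxy-3-methyloct-7-en-2-ol | C=C(I)CCC[C@H](C)[C@@H](O)C(OC)OC
F2 | step 10 | (2R,3S)-2-hydroxy-7-iodo-3-methyloct-7-enal | C=C(I)CCC[C@H](C)[C@@H](O)C=O
F3 | step 10 | methyl (2Z,5E)-2-(bromomethyl)-9-hydroxy-6-methylnona-2,5-dienoate | COC(=O)/C(CBr)=C/C/C=C(\C)CCCO
F4 | step 10 | (4S,5R)-5-[(1R,2S)-1-hydroxy-6-iodo-2-methylhept-6-en-1-yl]-4-[(2E)-6-hydroxy-3-methylhex-2-en-1-yl]-3-methylideneoxolan-2-one | C=C(I)CCC[C@H](C)[C@@H](O)[C@@H]1OC(=O)C(=C)[C@@H]1C/C=C(\C)CCCO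
F5 | step 10 | (4S,5R)-5-[(1R,2S)-1-hydroxy-6-iodo-2-methylhept-6-en-1-yl]-4-[(2E)-3-methyl-6-oxohex-2-en-1-yl]-3-methylideneoxolan-2-one | C=C(I)CCC[C@H](C)[C@@H](O)[C@@H]1OC(=O)C(=C)[C@@H]1C/C=C(\C)CCC=O
F6 | step 10 | (1R,2S)-6-iodo-2-methyl-1-{(2R,3S)-3-[(2E)-3-methyl-6-oxohex-2-en-1-yl]-4-methylidene-5-oxooxolan-2-yl}hept-6-en-1-yl acetate | C=C(I)CCC[C@H](C)[C@@H](OC(C)=O)[C@@H]1OC(=O)C(=C)[C@@H]1C/C=C(\C)CCC=O
F7 | step 7 | pent-4-yn-1-yl 2,4,6-tri(propan-2-yl)benzoate | C#CCCCOC(=O)c1c(C(C)C)cc(C(C)C)cc1C(C)C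
F8 | step 7 | (4E)-7-hydroxy-4-methylhept-4-en-1-yl 2,4,6-tri(propan-2-yl)benzoate | OCC/C=C(\C)CCCOC(=O)c1c(C(C)C)cc(C(C)C)cc1C(C)C
F9 | step 7 | (1S,4E)-7-hydroxy-4-methyl-1-[(S)-4-methylbenzenesulfinyl]hept-4-en-1-yl 2,4,6-tri(propan-2-yl)benzoate | OCC/C=C(\C)CC[C@@H](OC(=O)c1c(C(C)C)cc(C(C)C)cc1C(C)C)[S@@](=O)c1ccc(C)cc1
F10 | step 7 | (1S,4E)-4-methyl-1-[(S)-4-methylbenzenesulfinyl]-7-oxohept-4-en-1-yl 2,4,6-tri(propan-2-yl)benzoate | O=CC/C=C(\C)CC[C@@H](OC(=O)c1c(C(C)C)cc(C(C)C)cc1C(C)C)[S@@](=O)c1ccc(C)cc1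
F11 | step 7 | methyl (5E,9S)-3-hydroxy-6-methyl-2-methylidene-9-[(S)-4-methylbenzenesulfinyl]-9-{[2,4,6-tri(propan-2-yl)benzoyl]oxy}non-5-enoate (C3 epimers) | COC(=O)C(=C)C(O)C/C=C(\C)CC[C@@H](OC(=O)c1c(C(C)C)cc(C(C)C)cc1C(C)C)[S@@](=O)c1ccc(C)cc1
F12 | step 8 | 2-{(6S,7R)-8,8-dimethoxy-7-[(4-methoxyphenyl)methoxy]-6-methyloct-1-en-2-yl}-4,4,5,5-tetramethyl-1,3,2-dioxaborolane | C=C(B1OC(C)(C)C(C)(C)O1)CCC[C@H](C)[C@@H](OCc1ccc(OC)cc1)C(OC)OC
F13 | step 8 | (2R,3S)-2-[(4-methoxyphenyl)methoxy]-3-methyl-7-(4,4,5,5-tetramethyl-1,3,2-dioxaborolan-2-yl)oct-7-enal | C=C(B1OC(C)(C)C(C)(C)O1)CCC[C@H](C)[C@@H](OCc1ccc(OC)cc1)C=O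
F14 | step 8 | methyl (2Z,5E,9S)-6-methyl-9-[(S)-4-methylbenzenesulfinyl]-2-[(tributylstannyl)methyl]-9-{[2,4,6-tri(propan-2-yl)benzoyl]oxy}nona-2,5-dienoate | COC(=O)/C(C[Sn](CCCC)(CCCC)CCCC)=C/C/C=C(\C)CC[C@@H](OC(=O)c1c(C(C)C)cc(C(C)C)cc1C(C)C)[S@@](=O)c1ccc(C)cc1
F15 | step 8 | 13-O-(4-methoxybenzyl) ether of 21 | C=C(B1OC(C)(C)C(C)(C)O1)CCC[C@H](C)[C@@H](OCc1ccc(OC)cc1)[C@@H]2OC(=O)C(=C)[C@@H]2C/C=C(\C)CC[C@@H](OC(=O)c1c(C(C)C)cc(C(C)C)cc1C(C)C)[S@@](=O)c1ccc(C)cc1
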